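No run reaches the asked time: the last readings stand at 4.00 min, and the flask is asked at 6.0 min, later than any of them.

| flask | substrate | gas phase | free catalyst | impurity | remark | time |
|---|---|---|---|---|---|---|
| elm | 20 mM | 5.6 mM (held) | 0.58 mM | 0.17 mM | run made earlier |  |
| birch | 20 mM | 5.6 mM (held) | 0.58 mM | 0.39 mM | run made earlier |  |
| larch | 10 mM | 5.6 mM (held) | 0.58 mM | 0.26 mM | run made earlier |  |
| flask | 20 mM | 5.6 mM (held) | 0.58 mM | 0.26 mM |  | 6.0 min |

| run | time / min | target / % | substrate / % |
|---|---|---|---|
| elm | 0.500 | 5 | 96 |
| elm | 1.00 | 12 | 91 |
| elm | 1.50 | 15 | 82 |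
| elm | 2.00 | 18 | 79 |
| elm | 2.50 | 25 | 77 |
| elm | 3.00 | 24 | 76 |
| elm | 4.00 | 33 | 63 |
| birch | 0.200 | 0 | 98 |
| birch | 0.500 | 4 | 98 |
| birch | 1.00 | 5 | 94 |
| birch | 1.50 | 9 | 89 |
| birch | 2.00 | 14 | 87 |
| birch | 3.00 | 21 | 80 |
| birch | 4.00 | 29 | 71 |
| larch | 0.250 | 0 | 96 |
| larch | 0.500 | 3 | 97 |
| larch | 1.00 | 10 | 90 |
| larch | 2.00 | 23 | 77 |
| larch | 4.00 | 38 | 61 |

(each reading ± 1.5 percentage points)

- at the start none of the gas phase is in solution

1. how much target there is at 6.0 min, in percent of the substrate charged
2. the change that raises the amount of target at 6.0 min, in percent of the substrate charged most ("none" if none brings more than 2 percentage points) (epsilon / gamma / delta / none)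
3. amount of target at 6.0 min, in percent of the substrate charged, after delta

- epsilon: doubling the amount of free catalyst, all else as stated
- gamma: doubling the transfer coefficient of the gas phase, all else as stated
- delta: doubling the saturation concentration of gas phase, all else as stated

So I follow one substrate molecule and ask what its odds are, each minute, of becoming target. I take minus the logarithm of the fraction not yet target, divided by the time. This is a pseudo-first-order constant read from readings. Elm's last reading gives 0.100 min⁻¹, birch's 0.0856 min⁻¹. Larch, at a smaller charge, reads 0.120 min⁻¹, more than either, so I leave it out. The flask has the substrate charge of elm and birch, and its impurity lies between theirs, so I use their mean, the chance per minute 0.0929 min⁻¹.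

What does it give? If that chance holds to the asked time, I estimate target at 42.7 % at 6.0 min.

Which change helps? Birch carries extra impurity over elm worth 37.9 % of the free catalyst charge, yet elm's chance reads above birch's by a factor of 1.17. So if impurity takes free catalyst one for one, I expect little from epsilon. If the chance follows the gas, which no run tests, delta doubles it and I estimate target at 67.2 %. Gamma leaves saturation where it is, so I choose delta.

The forecast says 43 %, delta and 68 %: “Doubling saturation doubles the driving force and the dissolved gas, assuming first order in gas, which no run tested.” Its two amounts stand a little above my 42.7 % and 67.2 % .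

The flask gives 41.4 %, and delta gains 26 percentage points, reaching 67.5 %, against 9.6 points for gamma and 5.8 points for epsilon. Dissolved gas in the flask stands at 65.7 % of saturation at 3.00 min. Read back over 6.0 min, the flask's chance per minute is 0.0891 min⁻¹, against my 0.0929 min⁻¹.

    substrate → decomposition product (k = 2.10 × 10⁻⁵ s⁻¹)
    free catalyst + impurity → spent catalyst A (k = 6700 L mol⁻¹ s⁻¹)
    2 free catalyst → spent catalyst B (k = 24.0 L mol⁻¹ s⁻¹)
    substrate + dissolved gas + free catalyst → free catalyst + target (k = 5000 L² mol⁻² s⁻¹)
    gas phase ⇌ dissolved gas, rate k5*(csat - [dissolved gas]) (kL = 0.0160 s⁻¹)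

For the flask left until 25 min, the chance 0.0929 min⁻¹, held constant, gives 90.2 % target. The computed flask holds 70.3 % target, with free catalyst at 2.29 % of its charge.

(All runs stem from a simulated flask for substances that don't exist, noise included.)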